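The target and its isomer both grow from substrate and reagent, so I asked where those two additions come to rest.

    target + free catalyst ⇌ isomer of the product + free catalyst, rate k1*[free catalyst]*[target] forward; the back reaction follows from the equilibrium constant (k1 = 57.4 /M/min)
    substrate + reagent ⇌ target (K2 = 660 /M, k2 = 0.455 /M/min)
    substrate + reagent ⇌ isomer of the product (K3 = 248 /M, k3 = 0.195 /M/min)
    free catalyst + free catalyst ⇌ resting dimer (K4 = 13000 /M, k4 = 4500 /M/min)
    free catalyst + impurity → spent catalyst (k5 = 34600 /M/min)

substrate 19 mM; reagent 9.50 mM; free catalyst 38 µM; impurity 4.9 µM; time 8.0 d

1. how much target there is at 8.0 d, in percent of the substrate charged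
2. how much isomer of the product there is at 8.0 d, in percent of the substrate charged

A rate constant says how soon a step moves, and an equilibrium constant says where it stops. I counted turnovers first, to learn which of the two mattered. With reagent as charged, substrate has a forward half-life of 0.11 d by the step to target and 0.26 d by the step to isomer. The way back is first order, with constant k/K, so its half-life holds no concentration.

half-life of target going back: 0.698 d
half-life of isomer going back: 0.612 d
halvings in the run, on the longer one: 11.5

The back step of target was the longest of these clocks. By this estimate, that many halvings leave 0.0356 % of the starting gap to rest. So I expected thermodynamic control, and I reckoned the end from the equilibrium constants and the charges.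

At the end, c(target) is K_target c(substrate) c(reagent), and c(isomer) has the same form with K_isomer. Their sum, 908 /M, is the pooled constant: target plus isomer over the product of c(substrate) and c(reagent) at rest. Call target plus isomer x.

x = K_pool (c(substrate, charged) − x)(c(reagent, charged) − x)
x = 8.59 mM

The catalysed step between target and isomer has the constant K_isomer/K_target, which the two additions already imply, so it added no equation. Shared by the constants, x gave me target 32.9 % and isomer 12.3 % of the substrate charged.

The forecast said 32.9 % and 12.35 %, on the ground that “the cycle is thermodynamically consistent, so the system reaches full equilibrium”.

The flask held target 32.9 % and isomer 12.3 % at 8.0 d, and 32.9 % and 12.3 % at 80.0 d. The neighbour charged with 3.8 mM of reagent has the same back half-life, so the same 11.5 halvings. The pooled constant gives it x = 3.55 mM, which is target 13.6 % and isomer 5.10 %. That neighbour gave target 13.6 % and isomer 5.10 %, with 81 % of its substrate still unbound.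

(All constants belong to no real substance; what happens was integrated by code.)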